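(The numbers in the tables were generated by integration with made-up constants, and the scatter is random.)

In the maple run E is down to 8.1% of its charge at 80.0 min while XEQ reads 0%, so E goes first into something unseen, and XEQ comes up later, reaching 19.6% at 600 min. The new flasks differ in temperature, and each stands for 80 min.

| flask | E | Q | Z | temperature | remark | time |
|---|---|---|---|---|---|---|
| cedar | 0.25 M | 0.31 M | 140 mM (held) | 10 °C | run made earlier |  |
| maple | 0.25 M | 1.2 M | 140 mM (held) | 52 °C | run made earlier |  |
| larch | 0.50 M | 0.625 M | 140 mM (held) | 10 °C | run made earlier |  |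
| Sunday's | 0.25 M | 0.625 M | 140 mM (held) | 90 °C |  | 80 min |
| Tuesday's | 0.25 M | 0.625 M | 140 mM (held) | 65 °C |  | 80 min |
| Thursday's | 0.25 M | 0.625 M | 140 mM (held) | 40 °C |  | 80 min |
| Friday's | 0.25 M | 0.625 M | 140 mM (held) | 15 °C |  | 80 min |

| run | time / min | XEQ / % | E / % |
|---|---|---|---|
| cedar | 720 | 0.2 | 85.8 |
| cedar | 1500 | 0 | 71.0 |
| cedar | 2400 | 0.7 | 58.7 |
| cedar | 2880 | 0.4 | 53.0 |
| cedar | 4320 | 0 | 39.0 |
| maple | 50.0 | 0.3 | 20.8 |
| maple | 80.0 | 0 | 8.1 |
| maple | 120 | 1.8 | 2.3 |
| maple | 240 | 5.3 | 0 |
| maple | 360 | 11.2 | 0.2 |
| maple | 600 | 19.6 | 0 |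
| larch | 1200 | 0.2 | 64.8 |
| larch | 2400 | 0.5 | 46.2 |
| larch | 2880 | 1.0 | 38.6 |
| larch | 4320 | 0.3 | 26.3 |

(standard deviation of a reading: 0.5 percentage points)

- at the start none of Z is in solution

* which flask leads in amount of XEQ, in percent of the E charged ("all alike" within 1.5 percentage points) (Sunday's / Tuesday's / Thursday's / Friday's / all alike)
* how much XEQ is there at the end, in percent of the E charged: Sunday's
* how much XEQ is there at the end, in percent of the E charged: Tuesday's
* how much XEQ is there at the end, in percent of the E charged: Thursday's
* how much XEQ is there at the end, in percent of the E charged: Friday's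

My colleague and I argue at the board about Sunday's flask. Let κ be a pseudo-first-order constant for the rise of XEQ, so that XEQ as a fraction of the E charged is 1 − exp(−κ·time).

My colleague takes maple's last reading over its whole time, which gives κ = 3.64 × 10⁻⁴ /min. He doubles it for every 10 degrees, a factor of 13.9 up to 90 °C, and lets the clock run for the whole 80 min, which gives him 33.3% for Sunday's flask.

I accept the doubling but not the clock. At the start none of Z is in solution, and I suppose that XEQ needs dissolved Z, which I call X. The line through maple's XEQ readings at 120 min and 600 min meets zero at τ = 71.5 min, and I read that as the time constant of X coming up.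

So I count θ, the full-strength minutes, meaning the minutes at full X that equal the flask's rising X over time t: θ = t − τ·(1 − exp(−t/τ)). The zero of this scale is my colleague's case, X present from the first minute, with θ = t. For 80 min I get θ = 31.9 min.

Maple, reckoned on θ, gives κ = 4.13 × 10⁻⁴ /min. Doubled up to 90 °C that is 0.00575 /min, and like my colleague I carry it unchanged from maple's 1.2 M of Q to Sunday's 0.625 M, so I commit to 16.7% for Sunday's flask. I take τ to be the same at each temperature, so the new flasks share their θ, which leaves temperature to order them in my reckoning, and Sunday's is the hottest, so I also put it first.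

The forecast, which says “the hottest flask leads”, gives 32%, 4%, 0.1% and 0% from Sunday's to Friday's, and its 32% is what rates doubled for every 10 degrees from maple give, beside my colleague's 33.3%.

Sunday's flask gives 21.3% and leads Tuesday's 2.69%, Thursday's 0.0815% and Friday's 0%, and it stands 4.6 percentage points above my reckoning. At 80.0 min in Sunday's flask X is still made 1.23 times as fast as it is used up, each step taken net. My colleague's clock comes nearer in maple's long run: by my reckoning θ/t is 88.1% for maple at 600 min, against 39.9% for Sunday's. Read back through θ, Sunday's result gives κ = 0.00752 /min.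

    E + X → EX (k = 0.0280 /M/s, Ea = 83.0 kJ/mol)
    Z ⇌ X, rate k2*(csat - [X]) (kL = 2.00 × 10⁻⁴ /s)
    X + EQ → XEQ (k = 0.00180 /M/s, Ea = 90.0 kJ/mol)
    E + Q → EQ (k = 0.00800 /M/s, Ea = 74.0 kJ/mol)
    (constants at 90 °C)

Left until 5.0 h at the same temperature, Sunday's flask has θ = 230 min, so this κ gives 82.2% of XEQ. Computed, that flask holds 81.2%.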